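The route cuts two bonds at C4 of the oxolane (ring B): the tertiary C4–O bond and the C7–aryl bond to ring A. Both are made at once by adding the ring A aryl radical and a TEMPO oxygen across the exocyclic C4=C7 double bond of a 2,3-cis-2-aryl-3-(silyloxymethyl)-4-methyleneoxolane, the nitroxide entering anti to the C3 substituent. The alkene comes from an Evans syn-aldol of a cis-2,3-dihydrobenzofuran aldehyde (itself from an enantioselective rhodium carbenoid C–H insertion), O–H insertion of a diazoketone to the oxolan-3-one and methylenation. Reductive N–O cleavage and deprotection finish the synthesis.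

Key step: step 18

Locants and abbreviations: ring B is the oxolane with O1, C2 (aryl), C3 (CH2OH), C4 (OH and C7H2–ring A) and C5; primed locants belong to the dihydrobenzofuran; ring C is the aryl group on C2'. TIPS = triisopropylsilyl, TBS = tert-butyldimethylsilyl, TES = triethylsilyl. DHB = the (2R,3R)-3-(TBS-oxymethyl)-7-methoxy-2-[3-methoxy-4-(TIPS-oxy)phenyl]-2,3-dihydro-1-benzofuran-5-yl group (2',3'-cis), that is aldehyde 10 without its CHO group.

Remark on the target: read from the SMILES, aryl and hydroxymethyl are cis on both five-membered rings (C2'/C3' both R; C2/C3 both R), and at C4 (S) the OH is trans to the C3 CH2OH; the route is built for exactly this isomer, and alkene 24 and alkoxyamine 29 carry the same descriptors.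

Remark on design: the ring C phenol is carried as a TIPS ether, since an aryl TBS ether would not reliably pass LiOOH and TEMPONa; the ring A phenol stays an acetate, but its diazonium salt is made and kept water-free because an ester para to N2+ is an activated ester.

Assumption: Rh2(S-PTTL)4 is taken to give the (2'R,3'S) cis ester, by analogy with closely related 2-aryl substrates; if the first run shows the opposite sense, the enantiomeric catalyst Rh2(R-PTTL)4 is used.

Assumption: acid 12 is bought as a catalogue building block.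

Step 1
Reactants: 1 vanillin
Product: 2 3-methoxy-4-(TIPS-oxy)benzaldehyde
Conditions: TIPSCl, imidazole, DMF, rt
Reagents that add atoms: triisopropylsilyl chloride, CC(C)[Si](Cl)(C(C)C)C(C)C
Why: Imidazole-promoted silyl ether formation on the phenol, with the hindered TIPS group chosen because it has to survive hydride, LiOOH and TEMPONa later.

Step 2
Reactants: 2 3-methoxy-4-(TIPS-oxy)benzaldehyde
Product: 3 [3-methoxy-4-(TIPS-oxy)phenyl]methanol
Conditions: NaBH4, MeOH/THF, 0 °C
Reagents that add atoms: none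
Why: Borohydride reduction of an aryl aldehyde to the benzylic alcohol, which leaves the aryl silyl ether alone under brief cold conditions.

Step 3
Reactants: 3 [3-methoxy-4-(TIPS-oxy)phenyl]methanol; 4 5-iodovanillin
Product: 5 3-iodo-5-methoxy-4-{[3-methoxy-4-(TIPS-oxy)phenyl]methoxy}benzaldehyde
Conditions: PPh3, DIAD, THF, 0 °C to rt
Reagents that add atoms: none
Why: Mitsunobu etherification, in which the phenol of 4 (acidified by the para formyl group and the ortho iodine) is the pronucleophile and the neutral medium spares the aryl silyl ether and the aldehyde.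

Step 4
Reactants: 5 3-iodo-5-methoxy-4-{[3-methoxy-4-(TIPS-oxy)phenyl]methoxy}benzaldehyde
Product: 6 ethyl 2-diazo-2-(5-formyl-3-methoxy-2-{[3-methoxy-4-(TIPS-oxy)phenyl]methoxy}phenyl)acetate
Conditions: ethyl diazoacetate, Pd(PPh3)4 (5 mol %), Ag2CO3 (0.5 equiv), Et3N, toluene, rt
Reagents that add atoms: ethyl diazoacetate, CCOC(=O)C=[N+]=[N-]
Why: Palladium-catalysed cross-coupling of an aryl iodide with a diazoacetate, which arylates the diazo carbon with the diazo group kept, while Ag2CO3 takes up iodide and the weak amine base does not add the diazo ester to the aldehyde.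

Step 5
Reactants: 6 ethyl 2-diazo-2-(5-formyl-3-methoxy-2-{[3-methoxy-4-(TIPS-oxy)phenyl]methoxy}phenyl)acetate
Product: 7 ethyl (2R,3S)-5-formyl-7-methoxy-2-[3-methoxy-4-(TIPS-oxy)phenyl]-2,3-dihydro-1-benzofuran-3-carboxylate (2,3-cis)
Conditions: Rh2(S-PTTL)4 (dirhodium tetrakis[N-phthaloyl-(S)-tert-leucinate], 1 mol %), toluene, –78 °C
Reagents that add atoms: none
Why: Enantioselective intramolecular 1,5 C–H insertion of a donor/acceptor rhodium carbenoid into the benzylic O–CH2 group closes the dihydrofuran ring, the chiral carboxylate ligands setting C2' and C3' together and the concerted insertion giving the kinetic cis ester.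

Step 6
Reactants: 7 ethyl (2R,3S)-5-formyl-7-methoxy-2-[3-methoxy-4-(TIPS-oxy)phenyl]-2,3-dihydro-1-benzofuran-3-carboxylate
Product: 8 {(2R,3R)-7-methoxy-2-[3-methoxy-4-(TIPS-oxy)phenyl]-2,3-dihydro-1-benzofuran-3,5-diyl}dimethanol (2,3-cis)
Conditions: iBu2AlH, CH2Cl2, –78 to –20 °C; aq. sodium potassium tartrate (KNaC4H4O6)
Reagents that add atoms: none
Why: Hydride reduction of ester and aldehyde with a non-basic aluminium hydride, so the C3' centre next to the ester is reduced before it can epimerise to the trans series.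

Step 7
Reactants: 8 {(2R,3R)-7-methoxy-2-[3-methoxy-4-(TIPS-oxy)phenyl]-2,3-dihydro-1-benzofuran-3,5-diyl}dimethanol
Product: 10 (2R,3R)-3-(TBS-oxymethyl)-7-methoxy-2-[3-methoxy-4-(TIPS-oxy)phenyl]-2,3-dihydro-1-benzofuran-5-carbaldehyde (DHB–CHO), via hydroxy aldehyde 9 (not isolated)
Conditions: MnO2, CH2Cl2, rt; filter; then TBSCl, imidazole, rt
Reagents that add atoms: tert-butyldimethylsilyl chloride, CC(C)(C)[Si](C)(C)Cl
Why: Chemoselective MnO2 oxidation touches only the benzylic alcohol, and the remaining non-benzylic primary alcohol is then capped by silyl ether formation.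

Step 8
Reactants: 11 (R)-4-benzyl-2-oxazolidinone; 12 3-(TBS-oxy)propanoic acid
Product: 14 (R)-4-benzyl-3-[3-(TBS-oxy)propanoyl]oxazolidin-2-one, via mixed pivalic anhydride 13 (not isolated)
Conditions: PivCl, Et3N, THF, –20 °C; then 11, LiCl, –20 °C to rt
Reagents that add atoms: none
Why: N-acylation of the oxazolidinone through a mixed anhydride activated by LiCl/Et3N, which avoids an acid chloride of the silyloxy acid.

Step 9
Reactants: 14 (R)-4-benzyl-3-[3-(TBS-oxy)propanoyl]oxazolidin-2-one; 10 DHB–CHO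
Product: 17 (R)-4-benzyl-3-[(2R,3R)-3-DHB-3-hydroxy-2-(TBS-oxymethyl)propanoyl]oxazolidin-2-one (2,3-syn), via Z boron enolate 15 (not isolated), via boron aldolate 16 (not isolated)
Conditions: Bu2BOTf, iPr2NEt, CH2Cl2, –78 to 0 °C; then 10, –78 to 0 °C; pH 7 buffer, MeOH, H2O2, 0 °C
Reagents that add atoms: none
Why: Evans syn-aldol reaction, in which the covalent Z dibutylboron enolate (which does not expel the β-silyloxy group) reacts through a closed Zimmerman–Traxler chair with the benzyl group of the (R)-auxiliary blocking one enolate face, setting C2 and C3 of ring B (both R, syn) and turning any minor enantiomer of 10 into a separable diastereomer.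

Step 10
Reactants: 17 (R)-4-benzyl-3-[(2R,3R)-3-DHB-3-hydroxy-2-(TBS-oxymethyl)propanoyl]oxazolidin-2-one
Product: 18 (R)-4-benzyl-3-[(2R,3R)-3-DHB-2-(TBS-oxymethyl)-3-(TES-oxy)propanoyl]oxazolidin-2-one
Conditions: TESOTf, 2,6-lutidine, CH2Cl2, –78 to 0 °C
Reagents that add atoms: triethylsilyl triflate, CC[Si](CC)(CC)OS(=O)(=O)C(F)(F)F
Why: Silyl ether formation masks the secondary alcohol for the acid activation two steps on, TES being the one silyl group here that can later be removed selectively.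

Step 11
Reactants: 18 (R)-4-benzyl-3-[(2R,3R)-3-DHB-2-(TBS-oxymethyl)-3-(TES-oxy)propanoyl]oxazolidin-2-one
Product: 19 (2R,3R)-3-DHB-2-(TBS-oxymethyl)-3-(TES-oxy)propanoic acid
Conditions: LiOH, H2O2, THF/H2O, 0 °C; aq. Na2SO3; dilute HCl to pH 4
Reagents that add atoms: hydrogen peroxide, OO
Why: Hydrolytic removal of the auxiliary with LiOOH (selective exocyclic acyl cleavage), mild enough to leave the α-centre and the silyl ethers intact and to return the oxazolidinone.

Step 12
Reactants: 19 (2R,3R)-3-DHB-2-(TBS-oxymethyl)-3-(TES-oxy)propanoic acid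
Product: 21 (3R,4R)-1-diazo-4-DHB-3-(TBS-oxymethyl)-4-(TES-oxy)butan-2-one, via mixed carbonic anhydride 20 (not isolated)
Conditions: iBuOCOCl, Et3N, THF, –20 °C; then TMSCHN2, MeCN, 0 °C to rt
Reagents that add atoms: (trimethylsilyl)diazomethane, C[Si](C)(C)C=[N+]=[N-]
Why: Acylation of (trimethylsilyl)diazomethane by the mixed anhydride (Arndt–Eistert-type diazoketone synthesis) proceeds under neutral conditions that do not enolise the α-centre.

Step 13
Reactants: 21 (3R,4R)-1-diazo-4-DHB-3-(TBS-oxymethyl)-4-(TES-oxy)butan-2-one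
Product: 23 (2R,3R)-2-DHB-3-(TBS-oxymethyl)oxolan-4-one (ring B locants; 2,3-cis), via hydroxy diazoketone 22 (not isolated)
Conditions: PPTS (0.2 equiv), MeOH/CH2Cl2, 0 °C; NaHCO3 wash, solvent switch; Rh2(OAc)4 (2 mol %), CH2Cl2, rt, high dilution
Reagents that add atoms: none
Why: Mild acid methanolysis removes the secondary TES ether ahead of the two primary TBS ethers, and rhodium carbenoid O–H insertion then forms the O1–C5 bond and closes the five-membered ring B under neutral conditions that leave the cis C2/C3 centres untouched.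

Step 14
Reactants: 23 (2R,3R)-2-DHB-3-(TBS-oxymethyl)oxolan-4-one
Product: 24 (2R,3R)-2-DHB-3-(TBS-oxymethyl)-4-methylideneoxolane (2,3-cis)
Conditions: Zn, CH2Br2, TiCl4 (reagent aged in THF, –40 to 5 °C); 23 in CH2Cl2, 0 °C to rt
Reagents that add atoms: dibromomethane, BrCBr
Why: Lombardo methylenation is a non-basic carbonyl olefination, chosen because C3 next to the ketone is epimerisable and the β-silyloxy group could otherwise be eliminated.

Step 15
Reactants: 25 2-methoxy-4-nitrophenol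
Product: 26 2-methoxy-4-nitrophenyl acetate
Conditions: Ac2O, pyridine, DMAP (cat.), CH2Cl2, rt
Reagents that add atoms: acetic anhydride, CC(=O)OC(C)=O
Why: Acylation of the phenol (ester formation) gives a protecting group that tolerates diazotisation and radical conditions and is removed by mild methanolysis.

Step 16
Reactants: 26 2-methoxy-4-nitrophenyl acetate
Product: 27 4-amino-2-methoxyphenyl acetate
Conditions: H2 (1 atm), palladium on carbon (Pd/C), EtOAc, rt; used at once
Reagents that add atoms: none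
Why: Catalytic hydrogenation of the nitro group to the aniline under neutral conditions, with the product carried on directly to avoid O-to-N acetyl transfer.

Step 17
Reactants: 27 4-amino-2-methoxyphenyl acetate
Product: 28 4-acetoxy-3-methoxybenzenediazonium tetrafluoroborate
Conditions: NOBF4, MeCN, –40 to –10 °C; precipitate with Et2O; store cold and dry
Reagents that add atoms: nitrosonium tetrafluoroborate, N#[O+].F[B-](F)(F)F
Why: Diazotisation of the aniline with a nitrosonium salt in dry acetonitrile gives the tetrafluoroborate without aqueous acid, which protects the activated aryl acetate.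

Step 18
Reactants: 24 (2R,3R)-2-DHB-3-(TBS-oxymethyl)-4-methylideneoxolane; 28 4-acetoxy-3-methoxybenzenediazonium tetrafluoroborate
Product: 29 (2R,3R,4S)-4-[(4-acetoxy-3-methoxyphenyl)methyl]-2-DHB-3-(TBS-oxymethyl)-4-[(2,2,6,6-tetramethylpiperidin-1-yl)oxy]oxolane (ring B locants)
Conditions: 28 (3 equiv), PhCF3, rt; TEMPONa (3 equiv, THF stock solution from TEMPO and Na) added over 3 h; argon
Reagents that add atoms: TEMPONa (sodium 2,2,6,6-tetramethylpiperidin-1-olate), CC1(C)CCCC(C)(C)N1[O-].[Na+]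
Why: TEMPONa transfers one electron to the diazonium ion, which loses N2 to give the ring A aryl radical and TEMPO; the aryl radical adds to the unsubstituted alkene terminus C7 and the tertiary C4 radical so formed couples with the persistent nitroxide. The closest known reaction type is the radical oxyarylation of alkenes with arenediazonium salts and TEMPONa, here applied to a 1,1-dialkyl alkene; no ring is closed. The new C4 stereocentre is set in the C–O coupling, where the bulky nitroxide approaches the planar radical from the face opposite the adjacent C3 CH2OTBS group and the cis C2 aryl group, placing oxygen trans to the C3 substituent and the new benzyl group cis to it, as the target requires. Regioselectivity follows from the preference of aryl radicals for the CH2 terminus, which leads to the more substituted radical. The selectivity that must be won is addition over hydrogen abstraction from the benzylic ether C–H bonds at C2 and C2', and it is secured by the high rate of aryl radical addition to a 1,1-disubstituted alkene and by using the inexpensive diazonium salt and TEMPONa in excess with slow addition of the latter.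

Step 19
Reactants: 29 (2R,3R,4S)-4-[(4-acetoxy-3-methoxyphenyl)methyl]-2-DHB-3-(TBS-oxymethyl)-4-[(2,2,6,6-tetramethylpiperidin-1-yl)oxy]oxolane
Product: 30 (2R,3R,4S)-4-[(4-acetoxy-3-methoxyphenyl)methyl]-2-DHB-3-(TBS-oxymethyl)oxolan-4-ol
Conditions: Zn dust, AcOH/THF/H2O (3:1:1), 45 °C
Reagents that add atoms: none
Why: Reductive N–O cleavage of the alkoxyamine by dissolving zinc frees the tertiary alcohol without breaking the C4–O bond, so the C4 configuration is kept.

Step 20
Reactants: 30 (2R,3R,4S)-4-[(4-acetoxy-3-methoxyphenyl)methyl]-2-DHB-3-(TBS-oxymethyl)oxolan-4-ol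
Product: 32 CNP0284796.1 (target), via ring A phenol 31 (not isolated)
Conditions: K2CO3 (0.2 equiv), MeOH, 0 °C; concentrate; then Bu4NF/AcOH (1:1), THF, 0 °C to rt
Reagents that add atoms: none
Why: Base-catalysed methanolysis removes the aryl acetate while ring C is still silylated, and acetic-acid-buffered fluoride then cleaves all three Si–O bonds without building up a ring C phenoxide that could open the cis dihydrobenzofuran through a quinone methide.

Compound list
1 | vanillin | COc1cc(C=O)ccc1O | starting material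
2 | 3-methoxy-4-(TIPS-oxy)benzaldehyde | COc1cc(C=O)ccc1O[Si](C(C)C)(C(C)C)C(C)C | intermediate
3 | [3-methoxy-4-(TIPS-oxy)phenyl]methanol | COc1cc(CO)ccc1O[Si](C(C)C)(C(C)C)C(C)C | intermediate
4 | 5-iodovanillin (4-hydroxy-3-iodo-5-methoxybenzaldehyde) | COc1cc(C=O)cc(I)c1O | starting material
5 | 3-iodo-5-methoxy-4-{[3-methoxy-4-(TIPS-oxy)phenyl]methoxy}benzaldehyde | COc1cc(C=O)cc(I)c1OCc1ccc(O[Si](C(C)C)(C(C)C)C(C)C)c(OC)c1 | intermediate
6 | ethyl 2-diazo-2-(5-formyl-3-methoxy-2-{[3-methoxy-4-(TIPS-oxy)phenyl]methoxy}phenyl)acetate | CCOC(=O)C(=[N+]=[N-])c1cc(C=O)cc(OC)c1OCc1ccc(O[Si](C(C)C)(C(C)C)C(C)C)c(OC)c1 | intermediate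
7 | ethyl (2R,3S)-5-formyl-7-methoxy-2-[3-methoxy-4-(TIPS-oxy)phenyl]-2,3-dihydro-1-benzofuran-3-carboxylate (2,3-cis) | O=Cc1cc(OC)c2c(c1)[C@H](C(=O)OCC)[C@H](c1ccc(O[Si](C(C)C)(C(C)C)C(C)C)c(OC)c1)O2 | intermediate
8 | {(2R,3R)-7-methoxy-2-[3-methoxy-4-(TIPS-oxy)phenyl]-2,3-dihydro-1-benzofuran-3,5-diyl}dimethanol (2,3-cis) | OCc1cc(OC)c2c(c1)[C@H](CO)[C@H](c1ccc(O[Si](C(C)C)(C(C)C)C(C)C)c(OC)c1)O2 | intermediate
9 | (2R,3R)-3-(hydroxymethyl)-7-methoxy-2-[3-methoxy-4-(TIPS-oxy)phenyl]-2,3-dihydro-1-benzofuran-5-carbaldehyde | O=Cc1cc(OC)c2c(c1)[C@H](CO)[C@H](c1ccc(O[Si](C(C)C)(C(C)C)C(C)C)c(OC)c1)O2 | intermediate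
10 | (2R,3R)-3-(TBS-oxymethyl)-7-methoxy-2-[3-methoxy-4-(TIPS-oxy)phenyl]-2,3-dihydro-1-benzofuran-5-carbaldehyde (DHB–CHO, 2,3-cis) | O=Cc1cc(OC)c2c(c1)[C@H](CO[Si](C)(C)C(C)(C)C)[C@H](c1ccc(O[Si](C(C)C)(C(C)C)C(C)C)c(OC)c1)O2 | intermediate
11 | (R)-4-benzyl-2-oxazolidinone | O=C1OC[C@@H](Cc2ccccc2)N1 | starting material
12 | 3-(TBS-oxy)propanoic acid | OC(=O)CCO[Si](C)(C)C(C)(C)C | starting material
13 | 3-(TBS-oxy)propanoic pivalic anhydride | CC(C)(C)C(=O)OC(=O)CCO[Si](C)(C)C(C)(C)C | intermediate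
14 | (R)-4-benzyl-3-[3-(TBS-oxy)propanoyl]oxazolidin-2-one | O=C1OC[C@@H](Cc2ccccc2)N1C(=O)CCO[Si](C)(C)C(C)(C)C | intermediate
15 | Z dibutylboron enolate of 14 | O=C1OC[C@@H](Cc2ccccc2)N1/C(OB(CCCC)CCCC)=C/CO[Si](C)(C)C(C)(C)C | intermediate
16 | O-dibutylboryl aldolate of 17 | O=C1OC[C@@H](Cc2ccccc2)N1C(=O)[C@H](CO[Si](C)(C)C(C)(C)C)[C@@H](OB(CCCC)CCCC)c3cc(OC)c4c(c3)[C@H](CO[Si](C)(C)C(C)(C)C)[C@H](c3ccc(O[Si](C(C)C)(C(C)C)C(C)C)c(OC)c3)O4 | intermediate
17 | (R)-4-benzyl-3-[(2R,3R)-3-DHB-3-hydroxy-2-(TBS-oxymethyl)propanoyl]oxazolidin-2-one (2,3-syn) | O=C1OC[C@@H](Cc2ccccc2)N1C(=O)[C@H](CO[Si](C)(C)C(C)(C)C)[C@@H](O)c3cc(OC)c4c(c3)[C@H](CO[Si](C)(C)C(C)(C)C)[C@H](c3ccc(O[Si](C(C)C)(C(C)C)C(C)C)c(OC)c3)O4 | intermediate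
18 | (R)-4-benzyl-3-[(2R,3R)-3-DHB-2-(TBS-oxymethyl)-3-(TES-oxy)propanoyl]oxazolidin-2-one | O=C1OC[C@@H](Cc2ccccc2)N1C(=O)[C@H](CO[Si](C)(C)C(C)(C)C)[C@@H](O[Si](CC)(CC)CC)c3cc(OC)c4c(c3)[C@H](CO[Si](C)(C)C(C)(C)C)[C@H](c3ccc(O[Si](C(C)C)(C(C)C)C(C)C)c(OC)c3)O4 | intermediate
19 | (2R,3R)-3-DHB-2-(TBS-oxymethyl)-3-(TES-oxy)propanoic acid | OC(=O)[C@H](CO[Si](C)(C)C(C)(C)C)[C@@H](O[Si](CC)(CC)CC)c3cc(OC)c4c(c3)[C@H](CO[Si](C)(C)C(C)(C)C)[C@H](c3ccc(O[Si](C(C)C)(C(C)C)C(C)C)c(OC)c3)O4 | intermediate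
20 | mixed isobutyl carbonic anhydride of 19 | CC(C)COC(=O)OC(=O)[C@H](CO[Si](C)(C)C(C)(C)C)[C@@H](O[Si](CC)(CC)CC)c3cc(OC)c4c(c3)[C@H](CO[Si](C)(C)C(C)(C)C)[C@H](c3ccc(O[Si](C(C)C)(C(C)C)C(C)C)c(OC)c3)O4 | intermediate
21 | (3R,4R)-1-diazo-4-DHB-3-(TBS-oxymethyl)-4-(TES-oxy)butan-2-one | [N-]=[N+]=CC(=O)[C@H](CO[Si](C)(C)C(C)(C)C)[C@@H](O[Si](CC)(CC)CC)c3cc(OC)c4c(c3)[C@H](CO[Si](C)(C)C(C)(C)C)[C@H](c3ccc(O[Si](C(C)C)(C(C)C)C(C)C)c(OC)c3)O4 | intermediate
22 | (3R,4R)-1-diazo-4-DHB-4-hydroxy-3-(TBS-oxymethyl)butan-2-one | [N-]=[N+]=CC(=O)[C@H](CO[Si](C)(C)C(C)(C)C)[C@@H](O)c3cc(OC)c4c(c3)[C@H](CO[Si](C)(C)C(C)(C)C)[C@H](c3ccc(O[Si](C(C)C)(C(C)C)C(C)C)c(OC)c3)O4 | intermediate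
23 | (2R,3R)-2-DHB-3-(TBS-oxymethyl)oxolan-4-one (ring B locants, 2,3-cis) | O=C1CO[C@@H](c3cc(OC)c4c(c3)[C@H](CO[Si](C)(C)C(C)(C)C)[C@H](c3ccc(O[Si](C(C)C)(C(C)C)C(C)C)c(OC)c3)O4)[C@H]1CO[Si](C)(C)C(C)(C)C | intermediate
24 | (2R,3R)-2-DHB-3-(TBS-oxymethyl)-4-methylideneoxolane (2,3-cis) | C=C1CO[C@@H](c3cc(OC)c4c(c3)[C@H](CO[Si](C)(C)C(C)(C)C)[C@H](c3ccc(O[Si](C(C)C)(C(C)C)C(C)C)c(OC)c3)O4)[C@H]1CO[Si](C)(C)C(C)(C)C | intermediate
25 | 2-methoxy-4-nitrophenol | COc1cc([N+](=O)[O-])ccc1O | starting material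
26 | 2-methoxy-4-nitrophenyl acetate | COc1cc([N+](=O)[O-])ccc1OC(C)=O | intermediate
27 | 4-amino-2-methoxyphenyl acetate | COc1cc(N)ccc1OC(C)=O | intermediate
28 | 4-acetoxy-3-methoxybenzenediazonium tetrafluoroborate | COc1cc([N+]#N)ccc1OC(C)=O.F[B-](F)(F)F | intermediate
29 | (2R,3R,4S)-4-[(4-acetoxy-3-methoxyphenyl)methyl]-2-DHB-3-(TBS-oxymethyl)-4-[(2,2,6,6-tetramethylpiperidin-1-yl)oxy]oxolane | COc1cc(C[C@@]2(ON5C(C)(C)CCCC5(C)C)CO[C@@H](c3cc(OC)c4c(c3)[C@H](CO[Si](C)(C)C(C)(C)C)[C@H](c3ccc(O[Si](C(C)C)(C(C)C)C(C)C)c(OC)c3)O4)[C@H]2CO[Si](C)(C)C(C)(C)C)ccc1OC(C)=O | intermediate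
30 | (2R,3R,4S)-4-[(4-acetoxy-3-methoxyphenyl)methyl]-2-DHB-3-(TBS-oxymethyl)oxolan-4-ol | COc1cc(C[C@@]2(O)CO[C@@H](c3cc(OC)c4c(c3)[C@H](CO[Si](C)(C)C(C)(C)C)[C@H](c3ccc(O[Si](C(C)C)(C(C)C)C(C)C)c(OC)c3)O4)[C@H]2CO[Si](C)(C)C(C)(C)C)ccc1OC(C)=O | intermediate
31 | (2R,3R,4S)-2-DHB-4-[(4-hydroxy-3-methoxyphenyl)methyl]-3-(TBS-oxymethyl)oxolan-4-ol | COc1cc(C[C@@]2(O)CO[C@@H](c3cc(OC)c4c(c3)[C@H](CO[Si](C)(C)C(C)(C)C)[C@H](c3ccc(O[Si](C(C)C)(C(C)C)C(C)C)c(OC)c3)O4)[C@H]2CO[Si](C)(C)C(C)(C)C)ccc1O | intermediate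
32 | CNP0284796.1: (2R,3R,4S)-4-[(4-hydroxy-3-methoxyphenyl)methyl]-3-(hydroxymethyl)-2-[(2R,3R)-2-(4-hydroxy-3-methoxyphenyl)-3-(hydroxymethyl)-7-methoxy-2,3-dihydro-1-benzofuran-5-yl]oxolan-4-ol (ring B locants) | COc1cc(C[C@@]2(O)CO[C@@H](c3cc(OC)c4c(c3)[C@H](CO)[C@H](c3ccc(O)c(OC)c3)O4)[C@H]2CO)ccc1O | target

Total step count: 20. Longest linear sequence: 16 steps (steps 1–7, 9–14 and 18–20, from vanillin); step 8 and steps 15–17 are side branches.

Steps most likely to fail

Step 18. The aryl radical may abstract hydrogen from the benzylic ether positions C2–H and C2'–H instead of adding to the alkene. The tertiary C4 radical may lose a β-hydrogen to TEMPO instead of coupling with it, or the nitroxide may discriminate poorly between the two faces. The fallback sets out from 24 and returns at 32, using only ionic chemistry. Epoxidation of the exocyclic alkene with mCPBA/NaHCO3 from the face opposite the C3 CH2OTBS group should give the spiro-epoxide F1. In parallel, commercial 4-bromo-2-methoxyphenol is silylated (TIPSCl, imidazole) to the aryl bromide F2, which is converted with Mg in THF into the Grignard reagent F3. Opening of F1 at its CH2 terminus by F3 with catalytic CuI should give the tetrasilylated tertiary alcohol F4. Its C4 configuration is that of 30, because the epoxide oxygen enters on the face that the nitroxide would have taken and the C4–O bond is never broken. Bu4NF/AcOH in THF then removes all four silyl groups and gives 32 directly.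

Step 4. Oxidative addition and coupling at an iodide flanked by the bulky benzyloxy group may be slow, palladium may decompose the diazo ester to carbene dimers, or the base may add the diazo ester to the free aldehyde. The fallback sets out from 5 and returns at 6. The aldehyde is masked with HC(OMe)3 and catalytic PPTS in MeOH as the dimethyl acetal F5. Coupling of F5 with the Reformatsky reagent BrZnCH2CO2Et under Pd2(dba)3/XPhos in THF gives the arylacetate F6. Regitz diazo transfer with 4-acetamidobenzenesulfonyl azide and DBU in MeCN gives the diazo ester acetal F7, and hydrolysis of the acetal on wet silica gel returns 6.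

Step 14. The cis configuration at C3 may be lost by enolisation of the ketone, silanol may be eliminated from the β-silyloxy ketone, or the Lewis-acidic titanium reagent may open the benzylic C2–O bond and scramble C2. The fallback sets out from 23 and returns at 24 by a two-stage Peterson olefination. Addition of the weakly basic organocerium reagent made from Me3SiCH2Li and CeCl3 in THF at –78 °C should give the β-hydroxysilane F8. Elimination with KH in THF, at a stage where no epimerisable ketone remains, then gives 24.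

Further compounds
F1 | step 18 | spiro-epoxide of 24: (2R,3R)-2-DHB-3-(TBS-oxymethyl)oxolane-4-spiro-2'-oxirane with the oxirane oxygen trans to the C3 substituent | C1[C@@]2(O1)CO[C@@H](c3cc(OC)c4c(c3)[C@H](CO[Si](C)(C)C(C)(C)C)[C@H](c3ccc(O[Si](C(C)C)(C(C)C)C(C)C)c(OC)c3)O4)[C@H]2CO[Si](C)(C)C(C)(C)C
F2 | step 18 | (4-bromo-2-methoxyphenoxy)triisopropylsilane | COc1cc(Br)ccc1O[Si](C(C)C)(C(C)C)C(C)C
F3 | step 18 | [3-methoxy-4-(TIPS-oxy)phenyl]magnesium bromide | COc1cc([Mg]Br)ccc1O[Si](C(C)C)(C(C)C)C(C)C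
F4 | step 18 | (2R,3R,4S)-2-DHB-4-{[3-methoxy-4-(TIPS-oxy)phenyl]methyl}-3-(TBS-oxymethyl)oxolan-4-ol | COc1cc(C[C@@]2(O)CO[C@@H](c3cc(OC)c4c(c3)[C@H](CO[Si](C)(C)C(C)(C)C)[C@H](c3ccc(O[Si](C(C)C)(C(C)C)C(C)C)c(OC)c3)O4)[C@H]2CO[Si](C)(C)C(C)(C)C)ccc1O[Si](C(C)C)(C(C)C)C(C)C
F5 | step 4 | dimethyl acetal of 5 | COc1cc(C(OC)OC)cc(I)c1OCc1ccc(O[Si](C(C)C)(C(C)C)C(C)C)c(OC)c1
F6 | step 4 | ethyl 2-[5-(dimethoxymethyl)-3-methoxy-2-{[3-methoxy-4-(TIPS-oxy)phenyl]methoxy}phenyl]acetate | CCOC(=O)Cc1cc(C(OC)OC)cc(OC)c1OCc1ccc(O[Si](C(C)C)(C(C)C)C(C)C)c(OC)c1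
F7 | step 4 | ethyl 2-diazo-2-[5-(dimethoxymethyl)-3-methoxy-2-{[3-methoxy-4-(TIPS-oxy)phenyl]methoxy}phenyl]acetate | CCOC(=O)C(=[N+]=[N-])c1cc(C(OC)OC)cc(OC)c1OCc1ccc(O[Si](C(C)C)(C(C)C)C(C)C)c(OC)c1
F8 | step 14 | (2R,3R,4R)-2-DHB-3-(TBS-oxymethyl)-4-[(trimethylsilyl)methyl]oxolan-4-ol with the CH2SiMe3 group trans to the C3 substituent | C[Si](C)(C)C[C@]1(O)CO[C@@H](c3cc(OC)c4c(c3)[C@H](CO[Si](C)(C)C(C)(C)C)[C@H](c3ccc(O[Si](C(C)C)(C(C)C)C(C)C)c(OC)c3)O4)[C@H]1CO[Si](C)(C)C(C)(C)C
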